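## Retrosynthetic overview

1. Target 18 ⇐ trans ketone 17 by Felkin–Anh hydride reduction, which sets the carbinol carbon. Ring numbering used throughout: C1 bears the carbinol carbon, C2 the aryl group, C3=C4(Me), C5, C6(Me)2.
2. 17 ⇐ dienone 15 + coumarin-8-boronate 9 by rhodium-catalysed asymmetric 1,4-arylation. This forms the C2–aryl bond and sets C2; C1 is set by equilibration to trans.
3. 15 ⇐ arylzinc from iodide 8 + dienyl thioester 13 by palladium-catalysed Fukuyama acyl coupling.
4. 13 ⇐ prenal dimer 11, which delivers the whole carbocycle in one step. 8 and 9 ⇐ 5,7-dimethoxycoumarin 7 ⇐ 3,5-dimethoxyphenol 4 + ethyl propiolate 5 (palladium C–H annulation) ⇐ resorcinol 1 (iridium C–H borylation/oxidation).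
5. Ring order: the coumarin pyranone ring (step 3, shared by both aryl units) and the cyclohexadiene ring (step 6) are made independently; no ring is formed after fragment union.

In step 10 whichever antipode of the diene ligand gives the 2R product is used; the first run shows the sense of induction.

## Route

Step 1
Reactants: 1 resorcinol
Product: 2 1,3-dimethoxybenzene
Conditions: MeI (2.5 equiv), K2CO3 (3 equiv), acetone, reflux, 12 h
Reagents that add atoms: iodomethane, CI
Why: Williamson ether synthesis, in which both phenoxide oxygens are methylated by SN2 on iodomethane with K2CO3 as base.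

Step 2
Reactants: 2 1,3-dimethoxybenzene
Product: 4 3,5-dimethoxyphenol, via aryl pinacol boronate 3 (not isolated)
Conditions: [Ir(OMe)(cod)]2 (1 mol %), 4,4'-di-tert-butyl-2,2'-bipyridine (2 mol %), B2pin2 (0.6 equiv), THF, 80 °C; then KHSO5 (as 2KHSO5·KHSO4·K2SO4), acetone/H2O, rt
Reagents that add atoms: bis(pinacolato)diboron, CC1(C)OB(OC1(C)C)B1OC(C)(C)C(C)(C)O1 (boron group of 3 only); potassium peroxymonosulfate KHSO5, [K+].[O-]S(=O)(=O)OO (phenol oxygen of 4)
Why: Sterically controlled iridium-catalysed aromatic C–H borylation occurs only at C5, the one C–H with no ortho substituent, and the C–B bond is then oxidised in the same flask to the phenol (one-pot borylation/oxidation).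

Step 3
Reactants: 4 3,5-dimethoxyphenol; 5 ethyl propiolate
Product: 7 5,7-dimethoxy-2H-chromen-2-one, via Z-hydroxycinnamate ester 6 (not isolated)
Conditions: Pd(OAc)2 (3 mol %), CF3CO2H/CH2Cl2 (3:1), rt, 24 h
Reagents that add atoms: none
Why: Fujiwara-type palladium-catalysed C–H hydroarylation of the alkynoate (electrophilic palladation ortho to the OH, trans addition across the alkyne) gives the Z-cinnamate, which lactonises spontaneously, and the two ortho positions are equivalent so only one coumarin can form.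

Step 4
Reactants: 7 5,7-dimethoxy-2H-chromen-2-one
Product: 8 8-iodo-5,7-dimethoxy-2H-chromen-2-one
Conditions: N-iodosuccinimide (1.05 equiv), CF3CO2H (0.2 equiv), MeCN, 0 °C → rt, dark
Reagents that add atoms: N-iodosuccinimide, O=C1CCC(=O)N1I
Why: Electrophilic aromatic iodination at C8, which is para to the 5-methoxy and ortho to the 7-methoxy group and is the position expected by analogy with 5,7-dimethoxy benzopyranones, whereas C6 is buttressed between two methoxy groups and C3 is not nucleophilic enough.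

Step 5
Reactants: 8 8-iodo-5,7-dimethoxy-2H-chromen-2-one
Product: 9 5,7-dimethoxy-8-(4,4,5,5-tetramethyl-1,3,2-dioxaborolan-2-yl)-2H-chromen-2-one
Conditions: B2pin2 (1.5 equiv), Pd(dppf)Cl2 (5 mol %), KOAc (3 equiv), 1,4-dioxane, 90 °C
Reagents that add atoms: bis(pinacolato)diboron, CC1(C)OB(OC1(C)C)B1OC(C)(C)C(C)(C)O1
Why: Miyaura borylation (oxidative addition of the aryl iodide to zerovalent palladium, acetate-assisted transmetalation from B2pin2, reductive elimination), which tolerates ortho-alkoxy aryl halides and the lactone under the weak base KOAc.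

Step 6
Reactants: 10 3-methylbut-2-enal (two molecules)
Product: 11 4,6,6-trimethylcyclohexa-1,3-diene-1-carbaldehyde
Conditions: L-proline (30 mol %), DMF, −10 °C → rt, 24 h
Reagents that add atoms: none
Why: Known amine-catalysed formal [4+2] self-condensation of prenal, in which the dienamine of one molecule adds through its γ-carbon to the β-carbon of the iminium of the second, the ring closes by a Mannich-type step and the amine is eliminated to give this achiral dienal.

Step 7
Reactants: 11 4,6,6-trimethylcyclohexa-1,3-diene-1-carbaldehyde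
Product: 12 4,6,6-trimethylcyclohexa-1,3-diene-1-carboxylic acid
Conditions: NaClO2 (1.5 equiv), NaH2PO4 (2 equiv), 2-methylbut-2-ene (10 equiv), t-BuOH/H2O, 0 °C → rt
Reagents that add atoms: sodium chlorite, [Na+].[O-]Cl=O
Why: Pinnick oxidation, in which chlorous acid adds to the aldehyde and fragments to the acid while 2-methylbut-2-ene scavenges HOCl so that the diene is untouched.

Step 8
Reactants: 12 4,6,6-trimethylcyclohexa-1,3-diene-1-carboxylic acid
Product: 13 S-ethyl 4,6,6-trimethylcyclohexa-1,3-diene-1-carbothioate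
Conditions: EtSH (1.5 equiv), DCC (1.2 equiv), DMAP (10 mol %), CH2Cl2, 0 °C → rt
Reagents that add atoms: ethanethiol, CCS
Why: Steglich-type carbodiimide coupling, in which DCC activates the acid and DMAP transfers the acyl group to the thiol.

Step 9
Reactants: 8 8-iodo-5,7-dimethoxy-2H-chromen-2-one; 13 S-ethyl 4,6,6-trimethylcyclohexa-1,3-diene-1-carbothioate
Product: 15 5,7-dimethoxy-8-(4,6,6-trimethylcyclohexa-1,3-diene-1-carbonyl)-2H-chromen-2-one, via arylzinc iodide 14 (not isolated)
Conditions: 8 (1.3 equiv), Zn dust (activated with TMSCl and 1,2-dibromoethane), LiCl, THF, 50 °C; then 13, PdCl2(PPh3)2 (5 mol %), THF/toluene, 40 °C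
Reagents that add atoms: zinc, [Zn] (kept only in intermediate 14)
Why: LiCl-assisted direct zinc insertion gives an arylzinc that leaves the lactone untouched, and Fukuyama coupling (oxidative addition of the acyl C–S bond to zerovalent palladium, transmetalation, reductive elimination) gives the ketone without over-addition.

Step 10
Reactants: 15 5,7-dimethoxy-8-(4,6,6-trimethylcyclohexa-1,3-diene-1-carbonyl)-2H-chromen-2-one; 9 5,7-dimethoxy-8-(4,4,5,5-tetramethyl-1,3,2-dioxaborolan-2-yl)-2H-chromen-2-one
Product: 17 8-[(1S,2R)-2-(5,7-dimethoxy-2-oxo-2H-chromen-8-yl)-4,6,6-trimethylcyclohex-3-ene-1-carbonyl]-5,7-dimethoxy-2H-chromen-2-one, via cis-ketone 16 (not isolated)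
Conditions: 9 (2.0 equiv, two portions), [RhCl(C2H4)2]2 (2.5 mol %), 2,5-diphenylbicyclo[2.2.2]octa-2,5-diene (5.5 mol %, the antipode that leads to the 2R series), KOH (0.1 equiv), 1,4-dioxane/H2O (10:1), 50 °C, 12 h; then DBU (1.0 equiv), 50 °C, 6 h; aq. NH4Cl
Reagents that add atoms: none
Why: Proposed new method: a monovalent rhodium hydroxide complex of the two-fold symmetric chiral diene transmetalates with the electron-rich boronate 9, the aryl–rhodium species adds across the enone C1=C2 bond of 15 with the aryl group going to the β-carbon C2 from the face selected by the ligand (this sets C2 as R; 1,6-addition is disfavoured because C4 is fully substituted, and the coumarin C3=C4 bonds are shielded by the peri 5-methoxy groups), the oxa-π-allyl rhodium is hydrolysed to the ketone, and DBU then equilibrates C1 through the enol to the more stable trans-diequatorial (1S,2R) isomer, as is known for 2,6,6-trisubstituted cyclohex-3-enyl ketones; the closest known reaction type is the Hayashi–Miyaura asymmetric 1,4-addition of arylboron reagents to cyclic enones, which has not been shown for a 2,6-dioxygenated aryl donor or an α-branched 1-aroylcyclohexa-1,3-diene acceptor.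

Step 11
Reactants: 17 8-[(1S,2R)-2-(5,7-dimethoxy-2-oxo-2H-chromen-8-yl)-4,6,6-trimethylcyclohex-3-ene-1-carbonyl]-5,7-dimethoxy-2H-chromen-2-one
Product: 18 8-[(S)-[(1S,2R)-2-(5,7-dimethoxy-2-oxo-2H-chromen-8-yl)-4,6,6-trimethylcyclohex-3-en-1-yl](hydroxy)methyl]-5,7-dimethoxy-2H-chromen-2-one (CNP0324863.2)
Conditions: NaBH4 (2 equiv), CeCl3·7H2O (1.2 equiv), MeOH/THF (2:1), −40 → 0 °C
Reagents that add atoms: none
Why: Luche-type 1,2-reduction under Felkin–Anh control, in which the bulky aroyl aryl group lies over the axial C1–H and away from the C2 aryl group, the carbonyl oxygen sits next to the axial C2–H and not the axial C6 methyl, and hydride enters anti to the quaternary C6, which sets the carbinol carbon as S, while the lactones and the trisubstituted alkene are not reduced.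

## Compound list

1 | resorcinol (benzene-1,3-diol) | Oc1cccc(O)c1 | starting material
2 | 1,3-dimethoxybenzene | COc1cccc(OC)c1 | intermediate
3 | 2-(3,5-dimethoxyphenyl)-4,4,5,5-tetramethyl-1,3,2-dioxaborolane | COc1cc(OC)cc(B2OC(C)(C)C(C)(C)O2)c1 | intermediate (not isolated)
4 | 3,5-dimethoxyphenol | COc1cc(O)cc(OC)c1 | intermediate
5 | ethyl propiolate (ethyl prop-2-ynoate) | C#CC(=O)OCC | starting material
6 | ethyl (Z)-3-(2-hydroxy-4,6-dimethoxyphenyl)prop-2-enoate | CCOC(=O)/C=C\c1c(O)cc(OC)cc1OC | intermediate (not isolated)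
7 | 5,7-dimethoxy-2H-chromen-2-one (5,7-dimethoxycoumarin) | COc1cc(OC)c2ccc(=O)oc2c1 | intermediate
8 | 8-iodo-5,7-dimethoxy-2H-chromen-2-one | COc1cc(OC)c2ccc(=O)oc2c1I | intermediate
9 | 5,7-dimethoxy-8-(4,4,5,5-tetramethyl-1,3,2-dioxaborolan-2-yl)-2H-chromen-2-one | COc1cc(OC)c2ccc(=O)oc2c1B1OC(C)(C)C(C)(C)O1 | intermediate
10 | 3-methylbut-2-enal (prenal) | CC(C)=CC=O | starting material
11 | 4,6,6-trimethylcyclohexa-1,3-diene-1-carbaldehyde | O=CC1=CC=C(C)CC1(C)C | intermediate
12 | 4,6,6-trimethylcyclohexa-1,3-diene-1-carboxylic acid | OC(=O)C1=CC=C(C)CC1(C)C | intermediate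
13 | S-ethyl 4,6,6-trimethylcyclohexa-1,3-diene-1-carbothioate | CCSC(=O)C1=CC=C(C)CC1(C)C | intermediate
14 | (5,7-dimethoxy-2-oxo-2H-chromen-8-yl)zinc iodide (LiCl complex) | COc1cc(OC)c2ccc(=O)oc2c1[Zn]I | intermediate (not isolated)
15 | 5,7-dimethoxy-8-(4,6,6-trimethylcyclohexa-1,3-diene-1-carbonyl)-2H-chromen-2-one | COc1cc(OC)c2ccc(=O)oc2c1C(=O)C1=CC=C(C)CC1(C)C | intermediate
16 | 8-[(1R,2R)-2-(5,7-dimethoxy-2-oxo-2H-chromen-8-yl)-4,6,6-trimethylcyclohex-3-ene-1-carbonyl]-5,7-dimethoxy-2H-chromen-2-one (cis ketone) | COc1cc(OC)c2ccc(=O)oc2c1C(=O)[C@@H]1[C@H](c2c(OC)cc(OC)c3ccc(=O)oc23)C=C(C)CC1(C)C | intermediate (not isolated)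
17 | 8-[(1S,2R)-2-(5,7-dimethoxy-2-oxo-2H-chromen-8-yl)-4,6,6-trimethylcyclohex-3-ene-1-carbonyl]-5,7-dimethoxy-2H-chromen-2-one (trans ketone) | COc1cc(OC)c2ccc(=O)oc2c1C(=O)[C@H]1[C@H](c2c(OC)cc(OC)c3ccc(=O)oc23)C=C(C)CC1(C)C | intermediate
18 | 8-[(S)-[(1S,2R)-2-(5,7-dimethoxy-2-oxo-2H-chromen-8-yl)-4,6,6-trimethylcyclohex-3-en-1-yl](hydroxy)methyl]-5,7-dimethoxy-2H-chromen-2-one | COc1cc(OC)c2ccc(=O)oc2c1[C@@H](O)[C@H]1[C@H](c2c(OC)cc(OC)c3ccc(=O)oc23)C=C(C)CC1(C)C | target

## Step count and risks

Total step count: 11. Longest linear sequence: 7 steps (1 → 2 → 4 → 7 → 8 → 15 → 17 → 18, that is steps 1, 2, 3, 4, 9, 10, 11; the branch through step 5 is equally long). The carbocycle branch (steps 6, 7, 8) and the boronate (step 5) are made in parallel.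

**Step 10 (the new rhodium arylation).** The risks are slow insertion of the di-ortho-substituted aryl–rhodium into the α-branched enone, protodeboronation of 9 to 7, and low enantioselectivity. The fallback uses known chemistry, sets out from iodide 8 and rejoins the route at 17; it builds the ring by a Diels–Alder reaction of the kind used for 1-acyl-2,6,6-trimethylcyclohex-3-enes. Arylzinc 14 (from 8 as in step 9) is acylated with 3-methylbut-2-enoyl chloride (Pd(PPh3)4 cat., THF) to the aryl enone 5,7-dimethoxy-8-(3-methylbut-2-enoyl)-2H-chromen-2-one F1. A second portion of 8 undergoes Heck coupling with 2-methylbut-3-en-2-ol (Pd(OAc)2, P(o-tol)3, Et3N, MeCN, 80 °C) to the allylic alcohol 8-[(E)-3-hydroxy-3-methylbut-1-en-1-yl]-5,7-dimethoxy-2H-chromen-2-one F2. Dehydration (cat. pyridinium p-toluenesulfonate, toluene, 90 °C) gives the diene 5,7-dimethoxy-8-[(E)-3-methylbuta-1,3-dien-1-yl]-2H-chromen-2-one F3. Cycloaddition of F1 with F3 (toluene, 160 °C, sealed tube, or Me2AlCl in CH2Cl2) is regiochemically matched: the 1-aryl group directs "ortho" and the 3-methyl group "para" to the acyl carbon. DBU equilibration then gives the racemic trans ketone rac-8-[2-(5,7-dimethoxy-2-oxo-2H-chromen-8-yl)-4,6,6-trimethylcyclohex-3-ene-1-carbonyl]-5,7-dimethoxy-2H-chromen-2-one F4, which is resolved by preparative chromatography on a chiral stationary phase to give 17.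

**Step 11 (diastereoselectivity at the carbinol carbon).** Both carbonyl faces are flanked, by the C2 aryl group on one side and the C6 methyl groups on the other, so the Felkin preference could be low or reversed. The fallback exchanges the roles of nucleophile and carbonyl substituent: aryl addition to an aldehyde gives the opposite carbinol configuration for the same facial preference. It sets out from thioester 13 and rejoins at 18, and it relies on the step 10 conditions working on a thioester. 13 is arylated with 9 under the step 10 conditions to the trans thioester S-ethyl (1S,2R)-2-(5,7-dimethoxy-2-oxo-2H-chromen-8-yl)-4,6,6-trimethylcyclohex-3-ene-1-carbothioate F5. Fukuyama reduction (Et3SiH, Pd/C, acetone) gives the aldehyde (1S,2R)-2-(5,7-dimethoxy-2-oxo-2H-chromen-8-yl)-4,6,6-trimethylcyclohex-3-ene-1-carbaldehyde F6. Nozaki–Hiyama–Kishi coupling of F6 with iodide 8 (CrCl2, NiCl2 cat., DMF) delivers 18.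

**Step 9 (acyl coupling that forms a doubly hindered ketone).** Transmetalation of the di-ortho-substituted arylzinc to the acylpalladium thiolate may be slow. The fallback sets out from iodide 8 and dienal 11 and rejoins at 15. Nozaki–Hiyama–Kishi coupling (CrCl2, NiCl2 cat., DMF, rt) gives the racemic carbinol 8-[hydroxy(4,6,6-trimethylcyclohexa-1,3-dien-1-yl)methyl]-5,7-dimethoxy-2H-chromen-2-one F7, which is oxidised (MnO2, CH2Cl2) to 15.

Further compounds
F1 | step 10 | 5,7-dimethoxy-8-(3-methylbut-2-enoyl)-2H-chromen-2-one | COc1cc(OC)c2ccc(=O)oc2c1C(=O)C=C(C)C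
F2 | step 10 | 8-[(E)-3-hydroxy-3-methylbut-1-en-1-yl]-5,7-dimethoxy-2H-chromen-2-one | COc1cc(OC)c2ccc(=O)oc2c1/C=C/C(C)(C)O
F3 | step 10 | 5,7-dimethoxy-8-[(E)-3-methylbuta-1,3-dien-1-yl]-2H-chromen-2-one | COc1cc(OC)c2ccc(=O)oc2c1/C=C/C(C)=C
F4 | step 10 | rac-8-[2-(5,7-dimethoxy-2-oxo-2H-chromen-8-yl)-4,6,6-trimethylcyclohex-3-ene-1-carbonyl]-5,7-dimethoxy-2H-chromen-2-one (racemic trans ketone, 1:1 mixture of the 1S,2R and 1R,2S forms) | COc1cc(OC)c2ccc(=O)oc2c1C(=O)[C@H]1[C@H](c2c(OC)cc(OC)c3ccc(=O)oc23)C=C(C)CC1(C)C.COc1cc(OC)c2ccc(=O)oc2c1C(=O)[C@@H]1[C@@H](c2c(OC)cc(OC)c3ccc(=O)oc23)C=C(C)CC1(C)C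
F5 | step 11 | S-ethyl (1S,2R)-2-(5,7-dimethoxy-2-oxo-2H-chromen-8-yl)-4,6,6-trimethylcyclohex-3-ene-1-carbothioate | CCSC(=O)[C@H]1[C@H](c2c(OC)cc(OC)c3ccc(=O)oc23)C=C(C)CC1(C)C
F6 | step 11 | (1S,2R)-2-(5,7-dimethoxy-2-oxo-2H-chromen-8-yl)-4,6,6-trimethylcyclohex-3-ene-1-carbaldehyde | O=C[C@H]1[C@H](c2c(OC)cc(OC)c3ccc(=O)oc23)C=C(C)CC1(C)C
F7 | step 9 | rac-8-[hydroxy(4,6,6-trimethylcyclohexa-1,3-dien-1-yl)methyl]-5,7-dimethoxy-2H-chromen-2-one | COc1cc(OC)c2ccc(=O)oc2c1C(O)C1=CC=C(C)CC1(C)C
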